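To whoever takes the bench next: this flask holds 18 mM of solid substrate, counted per litre, with 23.4 mM of reagent, and I am reckoning its target at 4.0 h.

all flasks: reagent 23.4 mM
- delta: solid substrate 9 mM; run made earlier
- zeta: solid substrate 14 mM; run made earlier
- flask: solid substrate 18 mM; time 4.0 h

| run | time / h | target / % |
|---|---|---|
| delta | 0.167 | 4.4 |
| delta | 0.500 | 17.8 |
| delta | 0.833 | 28.0 |
| delta | 1.33 | 39.2 |
| delta | 2.00 | 48.1 |
| delta | 2.50 | 52.4 |
| zeta | 0.417 | 8.8 |
| zeta | 0.833 | 18.9 |
| zeta | 1.33 | 29.7 |
| zeta | 1.50 | 35.1 |
| zeta | 2.00 | 42.4 |
| zeta | 2.50 | 46.9 |

(each reading ± 0.5 percentage points)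

- as a solid, counted per litre of solution: solid substrate
- what was read earlier has a scatter of 0.5 percentage points, one standard deviation
- at the start none of the solid substrate is in solution

- how much target there is at 4.0 h, in percent of the solid substrate charged
- the change that raises the amount of target at 4.0 h, in percent of the solid substrate charged most ("none" if none brings more than 2 percentage points) (oak / cedar / larch / none)
- amount of target at 4.0 h, in percent of the solid substrate charged, after cedar

- oak: doubling the solubility of the solid substrate, all else as stated
- cedar: doubling the dissolution coefficient of the solid substrate, all else as stated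
- larch: doubling the amount of reagent, all else as stated

1. In the delta run I take the solid as gone by 1.33 h. The rise of target then slows from 0.133 h⁻¹ to 0.0860 h⁻¹ of the charge. So I read an e-fold time of 1.35 h for dissolved substrate: the tail lifetime, pseudo-first-order and rough, given the scatter.

2. Running that tail out gives delta a target share of 62.0% of what reacts.

3. Between 0.417 h and 1.33 h the zeta run makes 3.20 mM h⁻¹ of target; taking solid as still present there, I put dissolved substrate near 6.95 mM. This flask's solid should then last until 2.14 h.

4. For 4.0 h I reckon 9.68% of this flask's charge still dissolved, so I expect 56.0% target.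

5. Leave the dissolution coefficient alone: the hold-up in the zeta run reads 0.0326 h, far shorter than the lifetime, so I put cedar near 56.0% too. Doubled reagent should lift the share to 76.6%, so I pick larch.

The forecast, reckoned separately, says 57%, larch and 61% after cedar, holding that “More reagent improves selectivity”.

The flask gives 51.2%, larch and 51.4% after cedar.

    2 starting material → side product B (k = 0.00100 M⁻¹ s⁻¹)
    reagent → decomposition product (k = 7.80 × 10⁻⁷ s⁻¹)
    starting material + reagent → target (k = 0.00680 M⁻¹ s⁻¹)
    solid substrate ⇌ starting material, rate k4*(cs4 - [starting material]) while solid is left; crystals form when [starting material] > cs4 (solubility = 6.90 mM, k = 0.00400 s⁻¹)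
    starting material → side product A (k = 8.20 × 10⁻⁵ s⁻¹)

Of what has reacted in this flask by 4.0 h, 57.1% is target, lower than the share I carried from delta. For the neighbour flask with 94 mM of reagent, I scale the target part of the loss rate by the reagent charge. I reckon its tail lifetime at 0.470 h and its share at 86.8%. That neighbour flask holds 86.4% of target.

The data stem from a simulated flask on assumed constants, noise included.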